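- The partner is the molecule to follow, and the bench rule says one equivalent of it makes one equivalent of mono adduct.

| flask | substrate | partner | remark | time |
|---|---|---|---|---|
| Saturday's | 0.050 M | 0.050 M | run made earlier |  |
| Monday's | 0.050 M | 0.075 M | run made earlier |  |
| Wednesday's | 0.025 M | 0.10 M | run made earlier |  |
| flask | 0.050 M | 0.100 M |  | 3.0 h |

| run | time / min | mono adduct / % |
|---|---|---|
| Saturday's | 6.00 | 38.5 |
| Saturday's | 15.0 | 57.9 |
| Saturday's | 30.0 | 65.2 |
| Saturday's | 50.0 | 65.1 |
| Saturday's | 60.0 | 65.9 |
| Saturday's | 80.0 | 68.0 |
| Saturday's | 120 | 67.1 |
| Monday's | 15.0 | 73.5 |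
| Monday's | 30.0 | 81.8 |
| Monday's | 50.0 | 83.1 |
| Monday's | 60.0 | 87.1 |
| Monday's | 80.0 | 85.5 |
| Monday's | 90.0 | 86.9 |
| Monday's | 120 | 86.4 |
| Wednesday's | 10.0 | 80.6 |
| Wednesday's | 25.0 | 91.1 |
| Wednesday's | 50.0 | 92.7 |
| Wednesday's | 80.0 | 93.6 |
| Wednesday's | 120 | 92.0 |

(readings scatter by 1 percentage point)

- a reading or a percentage of mono adduct counts all its forms, free or not

- equivalents of partner to substrate, everything else as given, that leave most mono adduct at 3.0 h
- the amount of mono adduct then, in percent of the substrate charged
- the amount of mono adduct with the amounts as given

- Saturday's run, with equal charges, stays flat at about 66.3%, and Monday's at about 86.5%, so the rule fails on these readings.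
- My reckoning supposes that each partner molecule meets a fork: it either finds substrate or is lost. Call the even point the substrate concentration at which those two chances are equal.
- Adding up the forks gives, once the partner is gone: partner charged = substrate used + even point × ln(substrate charged / substrate left).
- Saturday's plateau gives 15.5 mM and Monday's 15.9 mM, so I take 15.7 mM.
- The border of the bench rule is the ratio of even point to substrate: by this reckoning, a partner's chance in Saturday's run goes from 76.1% at the start to 51.8% at the plateau.
- For the flask, I reckon 3.63% of the substrate left, so about 96.4% of it taken up.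
- Wednesday's run, at 4.00 equivalents, reads 6.4 percentage points below this reckoning. That gap is larger than the share of substrate I reckon left in the flask, though Wednesday's run also has less substrate than the flask, so I would stay near 2.00 equivalents.
- The forecast differs from me: it holds that “by 3 h the mixture should be at equilibrium” and gives 90% for the flask, with a best of 94% at 4 equiv.
- The flask gives 93.8%, and its best is 94.3% at 2.24 equiv, a lower ratio than the forecast's. At 3.00 h the flask keeps 0.075% of its partner, the limiting reagent despite the excess charged, and 2.6% of its substrate.

    substrate + partner → mono adduct (k = 2.30 L mol⁻¹ min⁻¹)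
    partner + mono adduct → double product (k = 0.0390 L mol⁻¹ min⁻¹)
    partner → decomposed reagent (k = 0.0310 min⁻¹)
    crystals ⇌ mono adduct, rate k4*(cs4 - [mono adduct]) while solid is left; crystals form when [mono adduct] > cs4 (solubility = 32.0 mM, k = 0.210 min⁻¹)

- Now take the same flask with 0.20 M of substrate. Solving the fork sum twice with the even point gives 54.6% of the substrate left, and that flask holds 54.3%.

All runs were computed for an exercise; the scatter is artificial.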